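**Retrosynthetic overview**

1. The strategy rests on the oxolane ring O1–C2–C3–C4–C5: C5 is an unsubstituted CH2 flanked by O1 and C4, and C4 carries the exocyclic C7', which is both 4-methoxybenzylic and acetoxylated. The array O1–C5–C4–C7'–OAc is what a formaldehyde Prins addition to an anisyl styrene leaves behind.
2. Target 19 ⇐ triacetate 18 by selective cleavage of the phenolic acetate only.
3. Key disconnection, the only ring formation: O1–C5, C4–C5 and C7'–OAc of 18 ⇐ homoallylic alcohol 13 + formaldehyde 14 + acetic acid 15.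
4. 13 ⇐ triol 12 (acetylation of the phenol and the primary hydroxyl) ⇐ Evans syn aldol adduct 11, which sets C2 and C3, from imide 7 and 4-acetoxybenzaldehyde 8.
5. 7 ⇐ (E)-acid 4 + auxiliary 5; 4 ⇐ Wittig reaction of 1 with 2.

Key step: step 6

Numbering used throughout: oxolane O1, C2 (aryl), C3 (bears C9H2–OAc), C4 (bears C7'), C5; the same labels are used for the corresponding atoms of the open-chain intermediates. The target is (2R,3S,4R,7'S), with the substituents at C2/C3 and C3/C4 trans.

Assumption: formaldehyde 14 is charged as paraformaldehyde, which cracks to the monomer under the acidic conditions of step 6.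

**Step 1**
Reactants: 1 4-methoxybenzaldehyde; 2 (2-carboxyethyl)triphenylphosphonium bromide
Product: 4 (E)-4-(4-methoxyphenyl)but-3-enoic acid, via phosphonium ylide 3 (not isolated)
Conditions: NaN(SiMe3)2 (2.2 equiv), THF, −78 °C → rt; then aq. HCl; recrystallisation
Reagents that add atoms: none
Why: Wittig olefination in which the carboxylate-bearing ylide should add to the aromatic aldehyde with the (E)-preference typical of ylides carrying an anionic group, and crystallisation of the acid should remove residual (Z)-isomer.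

**Step 2**
Reactants: 4 (E)-4-(4-methoxyphenyl)but-3-enoic acid; 5 (R)-4-benzyl-2-oxazolidinone
Product: 7 (R)-4-benzyl-3-[(E)-4-(4-methoxyphenyl)but-3-enoyl]oxazolidin-2-one, via mixed pivalic anhydride 6 (not isolated)
Conditions: t-BuCOCl, Et3N, THF, −20 °C; then LiCl, 5, −20 °C → rt
Reagents that add atoms: none
Why: N-acylation of the oxazolidinone through the mixed anhydride under LiCl/Et3N activation is mild enough to leave the styryl double bond in place and (E), and it does not touch the auxiliary stereocentre.

**Step 3**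
Reactants: 7 (R)-4-benzyl-3-[(E)-4-(4-methoxyphenyl)but-3-enoyl]oxazolidin-2-one; 8 4-acetoxybenzaldehyde
Product: 11 (R)-4-benzyl-3-[(2R,3E)-2-[(R)-(4-acetoxyphenyl)(hydroxy)methyl]-4-(4-methoxyphenyl)but-3-enoyl]oxazolidin-2-one, via dibutylboron (Z)-dienolate 9 (not isolated), via dibutylboron aldolate 10 (not isolated)
Conditions: Bu2BOTf, iPr2NEt, CH2Cl2, −78 → 0 °C; then 8, −78 → 0 °C; pH 7 phosphate buffer, MeOH (no peroxide)
Reagents that add atoms: none
Why: Evans syn aldol reaction in which the (Z)-boron dienolate should react at its α-carbon through a chair Zimmerman–Traxler transition state on the face away from the benzyl group of the (R)-auxiliary, setting C3 and C2 as the syn pair with the absolute sense required; the peroxide-free work-up spares the aryl acetate.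

**Step 4**
Reactants: 11 (R)-4-benzyl-3-[(2R,3E)-2-[(R)-(4-acetoxyphenyl)(hydroxy)methyl]-4-(4-methoxyphenyl)but-3-enoyl]oxazolidin-2-one
Product: 12 4-[(1R,2S,3E)-1-hydroxy-2-(hydroxymethyl)-4-(4-methoxyphenyl)but-3-en-1-yl]phenol
Conditions: LiBH4 (4 equiv), THF, 0 °C → rt; aq. NH4Cl
Reagents that add atoms: none
Why: Reductive cleavage of the N-acyl oxazolidinone by LiBH4 should take the exocyclic carbonyl to the C9 primary alcohol and release the auxiliary without touching C2 or C3; the aryl acetate is reduced off in the same operation, which is accepted because the phenol is re-acetylated in step 5.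

**Step 5**
Reactants: 12 4-[(1R,2S,3E)-1-hydroxy-2-(hydroxymethyl)-4-(4-methoxyphenyl)but-3-en-1-yl]phenol
Product: 13 4-[(1R,2S,3E)-2-(acetoxymethyl)-1-hydroxy-4-(4-methoxyphenyl)but-3-en-1-yl]phenyl acetate
Conditions: AcCl (2.15 equiv), 2,4,6-collidine, CH2Cl2, −78 → −20 °C
Reagents that add atoms: acetyl chloride, CC(=O)Cl
Why: Kinetically selective acetylation with acetyl chloride and a hindered pyridine base at low temperature should esterify the primary C9 hydroxyl and the phenol well ahead of the secondary benzylic C2 hydroxyl, which is shielded by the branched C3 and the aryl ring.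

**Step 6**
Reactants: 13 4-[(1R,2S,3E)-2-(acetoxymethyl)-1-hydroxy-4-(4-methoxyphenyl)but-3-en-1-yl]phenyl acetate; 14 formaldehyde (as paraformaldehyde); 15 acetic acid
Product: 18 4-[(2R,3S,4R)-3-(acetoxymethyl)-4-[(S)-acetoxy(4-methoxyphenyl)methyl]oxolan-2-yl]phenyl acetate, via oxocarbenium ion 16 (not isolated), via C7' benzylic cation 17 (not isolated)
Conditions: (CH2O)n (1.5 equiv), BF3·OEt2 (0.3 equiv, added last), AcOH/CH2Cl2 (1:4), 4 Å MS, −40 → −10 °C
Reagents that add atoms: none
Why: Prins cyclisation: under BF3·OEt2/AcOH the C2 hydroxyl of 13 condenses with formaldehyde to the O1=C5 oxocarbenium ion 16, the styrene carbon C4 adds to C5 and acetic acid takes up the resulting anisyl-stabilised C7' cation 17, so that O1–C5, C4–C5 and C7'–O are formed in one operation. The closest known reaction type is the Prins cyclisation of 4-aryl-but-3-en-1-ols with aldehydes, which gives oxolanes through an exocyclic benzylic cation, joined to the acetate-terminated Prins cyclisation run in BF3·OEt2/AcOH. The single ring closes in a five-membered mode that is exo to the C4=C7' bond and endo to the O1=C5 bond; it should win over the six-membered mode because only bond formation at C4 leaves the charge on the 4-methoxybenzylic carbon. C4 is controlled by the C3 stereocentre: in the envelope transition state the C2 aryl group, the C3 acetoxymethyl group and the styryl arm all lie pseudo-equatorial, which puts C7' trans to C9 (4R). C7' is controlled by the (E)-geometry together with C4: in the rotamer formed on cyclisation the new C4–C5 bond and O1 cover one lobe of the empty orbital while allylic strain keeps C4–H beside the anisyl ring, so acetic acid should enter anti to C5 (7'S). The step needs C4-over-C7' regioselectivity, no ionisation or 2-oxonia-Cope shift at C2 and kinetic capture at C7', and these rest on the anisyl donor, on the acetylated (no longer donating) phenol at C2 and on low temperature with substoichiometric Lewis acid.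

**Step 7**
Reactants: 18 4-[(2R,3S,4R)-3-(acetoxymethyl)-4-[(S)-acetoxy(4-methoxyphenyl)methyl]oxolan-2-yl]phenyl acetate
Product: 19 [(2R,3S,4R)-4-[(S)-acetoxy(4-methoxyphenyl)methyl]-2-(4-hydroxyphenyl)oxolan-3-yl]methyl acetate
Conditions: pyrrolidine (1.5 equiv), THF, 0 °C → rt; aq. NH4Cl
Reagents that add atoms: none
Why: Chemoselective aminolysis: phenoxide is a far better leaving group than an alkoxide, so the secondary amine should cleave only the aryl acetate and leave the primary C9 acetate, the 4-methoxybenzylic C7' acetate and all four stereocentres untouched.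

**Compound list**

1 | 4-methoxybenzaldehyde | COc1ccc(C=O)cc1 | starting material
2 | (2-carboxyethyl)triphenylphosphonium bromide | OC(=O)CC[P+](c1ccccc1)(c1ccccc1)c1ccccc1.[Br-] | starting material
3 | sodium 3-(triphenylphosphoranylidene)propanoate (phosphonium ylide) | [Na+].[O-]C(=O)CC=P(c1ccccc1)(c1ccccc1)c1ccccc1 | intermediate
4 | (E)-4-(4-methoxyphenyl)but-3-enoic acid | COc1ccc(/C=C/CC(=O)O)cc1 | intermediate
5 | (R)-4-benzyl-2-oxazolidinone | O=C1N[C@H](Cc2ccccc2)CO1 | starting material
6 | (E)-4-(4-methoxyphenyl)but-3-enoic pivalic anhydride | COc1ccc(/C=C/CC(=O)OC(=O)C(C)(C)C)cc1 | intermediate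
7 | (R)-4-benzyl-3-[(E)-4-(4-methoxyphenyl)but-3-enoyl]oxazolidin-2-one | COc1ccc(/C=C/CC(=O)N2[C@H](Cc3ccccc3)COC2=O)cc1 | intermediate
8 | 4-acetoxybenzaldehyde | CC(=O)Oc1ccc(C=O)cc1 | starting material
9 | dibutylboron (Z)-dienolate of 7 | COc1ccc(/C=C/C=C(\OB(CCCC)CCCC)N2[C@H](Cc3ccccc3)COC2=O)cc1 | intermediate
10 | dibutylboron aldolate of 11 | COc1ccc(/C=C/[C@@H](C(=O)N2[C@H](Cc3ccccc3)COC2=O)[C@@H](OB(CCCC)CCCC)c4ccc(OC(C)=O)cc4)cc1 | intermediate
11 | (R)-4-benzyl-3-[(2R,3E)-2-[(R)-(4-acetoxyphenyl)(hydroxy)methyl]-4-(4-methoxyphenyl)but-3-enoyl]oxazolidin-2-one | COc1ccc(/C=C/[C@@H](C(=O)N2[C@H](Cc3ccccc3)COC2=O)[C@@H](O)c4ccc(OC(C)=O)cc4)cc1 | intermediate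
12 | 4-[(1R,2S,3E)-1-hydroxy-2-(hydroxymethyl)-4-(4-methoxyphenyl)but-3-en-1-yl]phenol | COc1ccc(/C=C/[C@@H](CO)[C@@H](O)c2ccc(O)cc2)cc1 | intermediate
13 | 4-[(1R,2S,3E)-2-(acetoxymethyl)-1-hydroxy-4-(4-methoxyphenyl)but-3-en-1-yl]phenyl acetate | COc1ccc(/C=C/[C@@H](COC(C)=O)[C@@H](O)c2ccc(OC(C)=O)cc2)cc1 | intermediate
14 | formaldehyde (charged as paraformaldehyde) | C=O | starting material
15 | acetic acid | CC(=O)O | starting material
16 | O1=C5 oxocarbenium ion derived from 13 | COc1ccc(/C=C/[C@@H](COC(C)=O)[C@@H]([O+]=C)c2ccc(OC(C)=O)cc2)cc1 | intermediate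
17 | C7' benzylic cation with the oxolane closed | COc1ccc([CH+][C@H]2CO[C@@H](c3ccc(OC(C)=O)cc3)[C@@H]2COC(C)=O)cc1 | intermediate
18 | 4-[(2R,3S,4R)-3-(acetoxymethyl)-4-[(S)-acetoxy(4-methoxyphenyl)methyl]oxolan-2-yl]phenyl acetate | COc1ccc([C@@H](OC(C)=O)[C@H]2CO[C@@H](c3ccc(OC(C)=O)cc3)[C@@H]2COC(C)=O)cc1 | intermediate
19 | [(2R,3S,4R)-4-[(S)-acetoxy(4-methoxyphenyl)methyl]-2-(4-hydroxyphenyl)oxolan-3-yl]methyl acetate | COc1ccc([C@@H](OC(C)=O)[C@H]2CO[C@@H](c3ccc(O)cc3)[C@@H]2COC(C)=O)cc1 | target

Total step count: 7. Longest linear sequence: 7 steps (1 → 4 → 7 → 11 → 12 → 13 → 18 → 19).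

**Steps most likely to fail**

Step 6. The 4-methoxybenzylic cation may live long enough to rotate about C4–C7' before acetate arrives, or the product acetate may re-ionise under the Lewis acid; either would erode the facial selectivity at C7'. Protonation of the anisyl styrene ahead of oxocarbenium formation is a second way to lose material. The fallback takes the C7' configuration out of the ring closure and sets it by reagent control. It sets out from 13:
- The same formaldehyde Prins closure is run with paraformaldehyde in CF3CO2H/CH2Cl2 at 0 °C, so that the cation is taken up as the C7' trifluoroacetate F1 (both C7' epimers).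
- Brief treatment with aqueous NaHCO3/THF removes only the trifluoroacetyl group and should give the C7' alcohol F2 (both epimers).
- Dess–Martin periodinane in CH2Cl2, kept free of base, should converge both epimers on the aryl ketone F3.
- Reduction with BH3·SMe2 and 1-methyl-3,3-diphenyltetrahydro-1H,3H-pyrrolo[1,2-c][1,3,2]oxazaborole (the methyl CBS catalyst, as the antipode that gives the drawn C7' configuration) in THF at −20 °C, with the anisyl group acting as the large substituent, should give the (7'S)-alcohol F4.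
- Ac2O, pyridine and 4-(dimethylamino)pyridine then return the route to 18.

Step 5. The acylation may fail to discriminate fully between the primary/phenolic hydroxyls and the secondary benzylic hydroxyl, and acetyl migration between O9 and the C2 oxygen may follow, giving over- or mis-acetylated material. The fallback replaces kinetic discrimination by a protecting-group sequence. It sets out from 11:
- Et3SiOTf and 2,6-lutidine in CH2Cl2 at −78 °C should give the C2 triethylsilyl ether F5.
- LiBH4 in THF removes the auxiliary and the aryl acetate to give the silyl-protected phenol alcohol F6; the silyl group also shuts off retro-aldol cleavage at the hydride stage.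
- Exhaustive acetylation (Ac2O, pyridine, 4-(dimethylamino)pyridine) gives the silyl-protected diacetate F7.
- HF·pyridine in THF/pyridine at 0 °C frees the C2 hydroxyl without touching the acetates, and the route is rejoined at 13.

Step 3. The extended, anisyl-conjugated boron dienolate may react in part through its γ-carbon, or the doubly activated adduct may lose water or revert during work-up, lowering regio- and syn-selectivity. The fallback builds the two stereocentres first with the simpler crotonate-derived dienolate and attaches the anisyl group afterwards. It sets out from 5 and uses 8: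
- n-BuLi and (E)-but-2-enoyl chloride in THF at −78 °C give the N-crotonyl imide F8.
- Bu2BOTf/Et3N generates its boron dienolate, which should add to 8 at the α-carbon to give the α-vinyl syn aldol adduct F9.
- Cross-metathesis of F9 with 4-methoxystyrene using second-generation Grubbs catalyst in CH2Cl2 at 40 °C should install the (E)-anisylvinyl group, and the route is rejoined at 11.

**Further compounds**

F1 | step 6 | 4-[(2R,3S,4R)-3-(acetoxymethyl)-4-[(4-methoxyphenyl)(trifluoroacetoxy)methyl]oxolan-2-yl]phenyl acetate (both C7' epimers) | COc1ccc(C(OC(=O)C(F)(F)F)[C@H]2CO[C@@H](c3ccc(OC(C)=O)cc3)[C@@H]2COC(C)=O)cc1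
F2 | step 6 | 4-[(2R,3S,4R)-3-(acetoxymethyl)-4-[hydroxy(4-methoxyphenyl)methyl]oxolan-2-yl]phenyl acetate (both C7' epimers) | COc1ccc(C(O)[C@H]2CO[C@@H](c3ccc(OC(C)=O)cc3)[C@@H]2COC(C)=O)cc1
F3 | step 6 | 4-[(2R,3S,4R)-3-(acetoxymethyl)-4-(4-methoxybenzoyl)oxolan-2-yl]phenyl acetate | COc1ccc(C(=O)[C@H]2CO[C@@H](c3ccc(OC(C)=O)cc3)[C@@H]2COC(C)=O)cc1
F4 | step 6 | 4-[(2R,3S,4R)-3-(acetoxymethyl)-4-[(S)-hydroxy(4-methoxyphenyl)methyl]oxolan-2-yl]phenyl acetate | COc1ccc([C@@H](O)[C@H]2CO[C@@H](c3ccc(OC(C)=O)cc3)[C@@H]2COC(C)=O)cc1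
F5 | step 5 | (R)-4-benzyl-3-[(2R,3E)-2-[(R)-(4-acetoxyphenyl)(triethylsilyloxy)methyl]-4-(4-methoxyphenyl)but-3-enoyl]oxazolidin-2-one | COc1ccc(/C=C/[C@@H](C(=O)N2[C@H](Cc3ccccc3)COC2=O)[C@@H](O[Si](CC)(CC)CC)c4ccc(OC(C)=O)cc4)cc1
F6 | step 5 | 4-[(1R,2S,3E)-2-(hydroxymethyl)-4-(4-methoxyphenyl)-1-(triethylsilyloxy)but-3-en-1-yl]phenol | COc1ccc(/C=C/[C@@H](CO)[C@@H](O[Si](CC)(CC)CC)c2ccc(O)cc2)cc1
F7 | step 5 | 4-[(1R,2S,3E)-2-(acetoxymethyl)-4-(4-methoxyphenyl)-1-(triethylsilyloxy)but-3-en-1-yl]phenyl acetate | COc1ccc(/C=C/[C@@H](COC(C)=O)[C@@H](O[Si](CC)(CC)CC)c2ccc(OC(C)=O)cc2)cc1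
F8 | step 3 | (R)-4-benzyl-3-[(E)-but-2-enoyl]oxazolidin-2-one | C/C=C/C(=O)N1[C@H](Cc2ccccc2)COC1=O
F9 | step 3 | (R)-4-benzyl-3-[(2R)-2-[(R)-(4-acetoxyphenyl)(hydroxy)methyl]but-3-enoyl]oxazolidin-2-one | C=C[C@@H](C(=O)N1[C@H](Cc2ccccc2)COC1=O)[C@@H](O)c3ccc(OC(C)=O)cc3
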